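**Retrosynthetic overview**

1. Target 11 ⇐ dienol 10 by hydroxyl-directed epoxidation of the C1=C6 alkene, cis to the C2 hydroxyl (target numbering: C1 quaternary oxirane carbon, C2 carbinol, C3 benzoate carbon, C4=C5 alkene, C6 oxirane CH).
2. 10 ⇐ 7-oxanorbornadiene benzoate 9 by rhodium-catalysed SN2' anti opening of the oxygen bridge with benzoate, which sets C3 trans to the C2 oxygen and places the C4=C5 alkene.
3. 9 ⇐ bromo aldehyde 5 by reduction, spiro-oxirane closure, oxirane-to-allylic-alcohol isomerisation and benzoylation; the bromine is the activating group and stores the unsaturation.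
4. 5 ⇐ furan + 2-bromoacrolein by a catalytic enantioselective Diels–Alder reaction that forms C1–C2 and C5–C6. The enabling feature: in the cyclohexene ring the carbinol carbon C2 and the alkene carbon C5 are 1,4 to each other, so tying the C2 oxygen back to C5 reveals a 7-oxabicyclo[2.2.1]heptene, i.e. furan (C2–C5 plus that oxygen) and a C1/C6 dienophile carrying the CH2O arm.
5. Ring order: six-membered carbocycle and temporary oxygen bridge together (step 2), temporary spiro-oxirane (steps 3–4), bridge opened (step 6), oxirane of the target last (step 7).

Key step: step 2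

Assumption (sense of the two chiral catalysts): the face selectivity of the oxazaborolidinone in step 2 is taken from its behaviour with cyclopentadiene and that of the ferrocenyl diphosphine in step 6 from benzo-fused oxabicycles; if a calibration run shows the opposite sense, the mirror-image catalyst or ligand is used and nothing else changes.

**Route**

Step 1
Reactants: 1 acrolein
Product: 3 2-bromoacrolein, via 2,3-dibromopropanal 2 (not isolated)
Conditions: Br2, CH2Cl2, −78 → 0 °C; then Et3N, 0 °C → rt
Reagents that add atoms: bromine, BrBr
Why: Bromine adds across the C=C bond and triethylamine then removes the acidic alpha hydrogen with loss of the beta bromide (alkene bromination followed by dehydrobromination), which should give the 2-bromo enal with no stereocentre left.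

Step 2
Reactants: 3 2-bromoacrolein; 4 furan
Product: 5 (1S,2S,4S)-2-bromo-7-oxabicyclo[2.2.1]hept-5-ene-2-carbaldehyde (formyl exo, bromine endo)
Conditions: (4R)-2-butyl-4-(1H-indol-3-ylmethyl)-3-(4-methylphenylsulfonyl)-1,3,2-oxazaborolidin-5-one (10 mol%, from N-tosyl-(R)-tryptophan and BuB(OH)2), furan (5 equiv), CH2Cl2, −78 °C
Reagents that add atoms: none
Why: The boron of the oxazaborolidinone binds the formyl oxygen of s-cis 2-bromoacrolein, the indole ring stacks on one face of the bound dienophile, and furan adds to the open face in a concerted, asynchronous [4+2] cycloaddition (catalytic enantioselective Diels–Alder reaction of a 2-haloacrolein, known with this catalyst type for cyclopentadiene and for furan). The cycloaddition closes the six-membered carbocycle by suprafacial addition across furan C2 and C5, and because the diene is cyclic the same event leaves the furan oxygen as a one-atom bridge, which completes the two five-membered oxygen rings of the 7-oxabicyclo[2.2.1]heptene. Both bridgeheads C1 and C4 are set by the catalyst-controlled face of the dienophile combined with the formyl-exo (bromine-endo) transition state that 2-haloacroleins prefer; C2 is set by the same two elements and is erased in step 4. The step needs facial and exo selectivity together (a formyl-endo adduct from the same face would feed the mirror-image series) and low temperature, because an adduct of aromatic furan with an activated dienophile can revert; the bromine secures the exo mode and the reactivity at −78 °C, and the crude adduct is reduced at once in step 3. In one operation the step should deliver all seven carbons of the target core, the oxygen of the future secondary alcohol with its absolute configuration, the leaving-group oxygen at the future alkene carbon, and the single source of chirality from which the other three stereocentres are relayed.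

Step 3
Reactants: 5 (1S,2S,4S)-2-bromo-7-oxabicyclo[2.2.1]hept-5-ene-2-carbaldehyde
Product: 7 (1S,2S,4S)-spiro[7-oxabicyclo[2.2.1]hept-5-ene-2,2'-oxirane] (oxirane oxygen exo), via bromohydrin 6 (not isolated)
Conditions: NaBH4, MeOH–CH2Cl2, −78 → 0 °C; then K2CO3, MeOH, rt
Reagents that add atoms: none
Why: Borohydride reduction of the aldehyde should give the primary alcohol and switch off retro-cycloaddition, and carbonate then closes the oxirane by an intramolecular Williamson displacement (3-exo-tet) of the tertiary bromide with inversion, the oxygen entering on the exo face opposite the endo bromine, while the bridgeheads stay untouched and the spiro centre is only temporary.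

Step 4
Reactants: 7 (1S,2S,4S)-spiro[7-oxabicyclo[2.2.1]hept-5-ene-2,2'-oxirane]
Product: 8 [(1S,4R)-7-oxabicyclo[2.2.1]hepta-2,5-dien-2-yl]methanol
Conditions: Et2Al(TMP) (from Et2AlCl and LiTMP, 3 equiv), toluene, 0 °C; aqueous potassium sodium tartrate work-up
Reagents that add atoms: none
Why: Aluminium amide-mediated isomerisation of an oxirane to an allylic alcohol, in which aluminium binds the oxirane oxygen and the amide nitrogen removes the exo hydrogen at C3 that lies syn-periplanar to the breaking exo C2–O bond through a cyclic transition state; C3 is the only neighbour that can lose a hydrogen (the other is the bridgehead), so only the ring alkene and the primary allylic alcohol should form.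

Step 5
Reactants: 8 [(1S,4R)-7-oxabicyclo[2.2.1]hepta-2,5-dien-2-yl]methanol
Product: 9 [(1S,4R)-7-oxabicyclo[2.2.1]hepta-2,5-dien-2-yl]methyl benzoate
Conditions: BzCl, Et3N, 4-(dimethylamino)pyridine (cat.), CH2Cl2, 0 °C
Reagents that add atoms: benzoyl chloride, O=C(Cl)c1ccccc1
Why: Nucleophile-catalysed acylation of the primary allylic alcohol under basic conditions, which the acid-sensitive oxanorbornadiene should tolerate.

Step 6
Reactants: 9 [(1S,4R)-7-oxabicyclo[2.2.1]hepta-2,5-dien-2-yl]methyl benzoate
Product: 10 [(5R,6R)-5-(benzoyloxy)-6-hydroxycyclohexa-1,3-dien-1-yl]methyl benzoate (benzoate and hydroxyl trans)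
Conditions: [Rh(cod)Cl]2 (2.5 mol%), (R)-1-[(S)-2-(diphenylphosphino)ferrocenyl]ethyldi-tert-butylphosphine (6 mol%), PhCO2H (3 equiv), Et3N (3 equiv), THF, 60 °C
Reagents that add atoms: benzoic acid, O=C(O)c1ccccc1
Why: Rhodium-catalysed asymmetric ring opening of an oxabicyclic alkene with a carboxylate nucleophile, in which monovalent rhodium binds the exo face of the disubstituted alkene and the bridge oxygen, ionises the bridgehead C4–O bond remote from the substituted alkene with allylic transposition, and benzoate attacks the allyl terminus C6 next to the retained carbinol carbon from the face opposite the metal, so the new benzoate centre is set trans to the old bridge oxygen; the matched ligand decides which bridgehead bond breaks and should send the minor enantiomer of 9 to a separable regioisomer.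

Step 7
Reactants: 10 [(5R,6R)-5-(benzoyloxy)-6-hydroxycyclohexa-1,3-dien-1-yl]methyl benzoate
Product: 11 [(1S,2S,3R,6R)-3-(benzoyloxy)-2-hydroxy-7-oxabicyclo[4.1.0]hept-4-en-1-yl]methyl benzoate (oxirane cis to the 2-hydroxyl, 3-benzoate trans to it)
Conditions: VO(acac)2 (5 mol%), t-BuOOH (decane), CH2Cl2, 0 °C
Reagents that add atoms: tert-butyl hydroperoxide, CC(C)(C)OO
Why: Hydroxyl-directed vanadium-catalysed epoxidation, in which the pentavalent vanadium alkoxide of the secondary allylic alcohol delivers the peroxide oxygen to the adjacent trisubstituted alkene on the face of the hydroxyl and so sets both oxirane centres cis to it, while the other alkene has no directing hydroxyl and the benzoate on the opposite face does not interfere.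

**Compound list**

1 | acrolein | C=CC=O | starting material
2 | 2,3-dibromopropanal (racemic) | O=CC(Br)CBr | intermediate
3 | 2-bromoacrolein | C=C(Br)C=O | intermediate
4 | furan | c1ccoc1 | starting material
5 | (1S,2S,4S)-2-bromo-7-oxabicyclo[2.2.1]hept-5-ene-2-carbaldehyde | O=C[C@]1(Br)C[C@H]2C=C[C@@H]1O2 | intermediate
6 | [(1S,2R,4S)-2-bromo-7-oxabicyclo[2.2.1]hept-5-en-2-yl]methanol | OC[C@]1(Br)C[C@H]2C=C[C@@H]1O2 | intermediate
7 | (1S,2S,4S)-spiro[7-oxabicyclo[2.2.1]hept-5-ene-2,2'-oxirane] | C1O[C@@]12C[C@H]3C=C[C@@H]2O3 | intermediate
8 | [(1S,4R)-7-oxabicyclo[2.2.1]hepta-2,5-dien-2-yl]methanol | OCC1=C[C@H]2C=C[C@@H]1O2 | intermediate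
9 | [(1S,4R)-7-oxabicyclo[2.2.1]hepta-2,5-dien-2-yl]methyl benzoate | O=C(OCC1=C[C@H]2C=C[C@@H]1O2)c1ccccc1 | intermediate
10 | [(5R,6R)-5-(benzoyloxy)-6-hydroxycyclohexa-1,3-dien-1-yl]methyl benzoate | O=C(OCC1=CC=C[C@@H](OC(=O)c2ccccc2)[C@@H]1O)c1ccccc1 | intermediate
11 | [(1S,2S,3R,6R)-3-(benzoyloxy)-2-hydroxy-7-oxabicyclo[4.1.0]hept-4-en-1-yl]methyl benzoate | O=C(OC[C@@]12O[C@@H]1C=C[C@@H](OC(=O)c1ccccc1)[C@@H]2O)c1ccccc1 | target

**Step count and risks**

Total step count: 7. Longest linear sequence: 7 steps (1 → 11).

Steps most likely to fail:

Step 6. The rhodium catalyst may isomerise the oxanorbornadiene to phenols, the dienol product may aromatise by loss of benzoic acid or water, or the wrong bridgehead C–O bond may ionise. Fallback: the oxirane is installed before the bridge is opened, so that no diene is ever present. Setting out from 8, VO(acac)2 and t-BuOOH should epoxidise the hydroxymethyl-bearing alkene on its exo face to the exo-epoxy alcohol F1. Benzoylation (BzCl, Et3N) gives the epoxy benzoate F2. The rhodium/ligand/benzoic acid opening of the one remaining alkene then gives 11 directly, where the fallback returns to the route. In F2 the endo CH2OBz arm lies near the carbon that benzoate must attack, so the ligand has to override a steric bias there.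

Step 4. Metalation of the oxirane CH2 or a Lewis acid-induced skeletal rearrangement may compete with the syn beta-elimination. Fallback: the alkene is made by base-induced dehydrobromination instead. Setting out from 5, reduction with NaBH4 alone gives bromohydrin 6, now isolated. TBSCl and imidazole give the silyl ether F3. KOtBu in DMSO–THF should eliminate HBr into the ring to give the dienyl silyl ether F4. Bu4NF then frees 8, where the fallback returns.

Step 2. Facial or exo selectivity may be insufficient, or the adduct may lose enantiopurity by retro-cycloaddition and uncatalysed recombination. Fallback: chirality is introduced at step 6 instead. Setting out from 3 and 4, a ZnI2-promoted cycloaddition without chiral catalyst gives 5 together with its mirror image F5. Steps 3–5 unchanged carry the pair through the mirror-image bromohydrin F6 (not isolated), the mirror-image spiro-oxirane F7, the mirror-image alcohol F8 and the mirror-image benzoate F9. In step 6 the enantiopure ligand then acts as a regiodivergent parallel kinetic resolution: 9 should give 10, while F9 should give the regioisomeric dienol F10, which is removed by chromatography. The fallback returns at 10 and can deliver at most half of the material.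

Further compounds

F1 | step 6 | [2,3-exo-epoxy-7-oxabicyclo[2.2.1]hept-5-en-2-yl]methanol, oxirane oxygen syn to the bridge oxygen, bridgeheads as in 8 | OC[C@@]12O[C@@H]1[C@H]3C=C[C@@H]2O3
F2 | step 6 | [2,3-exo-epoxy-7-oxabicyclo[2.2.1]hept-5-en-2-yl]methyl benzoate, benzoate of F1 | O=C(OC[C@@]12O[C@@H]1[C@H]3C=C[C@@H]2O3)c1ccccc1
F3 | step 4 | tert-butyldimethylsilyl ether of 6 | CC(C)(C)[Si](C)(C)OC[C@]1(Br)C[C@H]2C=C[C@@H]1O2
F4 | step 4 | tert-butyldimethylsilyl ether of 8 | CC(C)(C)[Si](C)(C)OCC1=C[C@H]2C=C[C@@H]1O2
F5 | step 2 | (1R,2R,4R)-2-bromo-7-oxabicyclo[2.2.1]hept-5-ene-2-carbaldehyde, mirror image of 5 | O=C[C@@]1(Br)C[C@@H]2C=C[C@H]1O2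
F6 | step 2 | [(1R,2S,4R)-2-bromo-7-oxabicyclo[2.2.1]hept-5-en-2-yl]methanol, mirror image of 6 | OC[C@@]1(Br)C[C@@H]2C=C[C@H]1O2
F7 | step 2 | (1R,2R,4R)-spiro[7-oxabicyclo[2.2.1]hept-5-ene-2,2'-oxirane], mirror image of 7 | C1O[C@]12C[C@@H]3C=C[C@H]2O3
F8 | step 2 | [(1R,4S)-7-oxabicyclo[2.2.1]hepta-2,5-dien-2-yl]methanol, mirror image of 8 | OCC1=C[C@@H]2C=C[C@H]1O2
F9 | step 2 | [(1R,4S)-7-oxabicyclo[2.2.1]hepta-2,5-dien-2-yl]methyl benzoate, mirror image of 9 | O=C(OCC1=C[C@@H]2C=C[C@H]1O2)c1ccccc1
F10 | step 2 | [(3R,4R)-4-(benzoyloxy)-3-hydroxycyclohexa-1,5-dien-1-yl]methyl benzoate, regioisomer of 10 | O=C(OCC1=C[C@@H](O)[C@H](OC(=O)c2ccccc2)C=C1)c1ccccc1
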